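Readings and results come from a simulation for substances that don't exist; noise was put on by code.

Divide the free base charged by the electrophile charged. Taking each reacted electrophile to set one acid free, this ratio, the cover30.0%, is the share reacted up to which free base can take up that acid.

| flask | electrophile | nucleophile | free base | remark | time |
|---|---|---|---|---|---|
| winter | 0.20 M | 0.40 M | 0.060 M | the very flask that is asked about, followed so far |  |
| noon | 0.20 M | 0.40 M | 0.040 M | run made earlier |  |
| flask | 0.20 M | 0.400 M | 0.0600 M |  | 30 min |

| run | time / min | electrophile / % | target / % |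
|---|---|---|---|
| winter | 0.833 | 85.9 | 13.6 |
| winter | 1.50 | 77.7 | 20.4 |
| winter | 2.50 | 67.7 | 32.2 |
| winter | 3.00 | 61.5 | 34.6 |
| winter | 4.00 | 53.3 | 44.4 |
| winter | 5.00 | 50.0 | 49.6 |
| noon | 1.00 | 84.8 | 16.1 |
| noon | 1.33 | 81.4 | 18.7 |
| noon | 2.00 | 72.1 | 27.6 |
| noon | 3.00 | 63.9 | 33.7 |
| noon | 5.00 | 49.9 | 47.2 |
| noon | 8.00 | 36.5 | 58.8 |
| noon | 12.0 | 26.8 | 69.4 |

(readings scatter by 1 percentage point)

- the earlier runs do not show how much of nucleophile is bound; that part of a forecast is a guess

- part of the electrophile that has reacted at 30 min
- share of the unused nucleophile that is free and not bound as protonated nucleophile, at 30 min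

The winter run is this flask followed so far. It holds 0.060 M of free base against 0.040 M in the noon run, yet at 5.00 min the two runs read 50.0% and 49.9% of electrophile. Comparing rates clears this up. Below the noon cover, 20.0%, the two runs have equal free nucleophile. Past its cover, a run loses at worst two nucleophile per electrophile, one consumed and one bound. At a share reacted of 0.5, this reckoning leaves 0.260 M in winter and 0.240 M at noon, a lead of 8.33% in rate, which a scatter of 1 percentage point hides. The lead drifts upward as nucleophile shrinks, to 12.5% at 0.7.

The forecast gave 90.5% (87% to 94%) reacted and 47% (39% to 72%) free, adding “Partial binding would raise both values, so I shade upward”.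

The flask gives 88.7% reacted and 60.1% free.

    2 electrophile → homo dimer (k = 0.0250 M⁻¹ min⁻¹)
    acid set free + free base ⇌ salt of the base, settled at all times (K = 11000 M⁻¹)
    nucleophile + acid set free ⇌ protonated nucleophile, settled at all times (K = 37.0 M⁻¹)
    electrophile + nucleophile ⇌ acid set free + target (K = 1.60, k = 0.420 M⁻¹ min⁻¹)

In the flask, the forward step to target uses electrophile 17 times as fast as the homo dimer step just after the start, and 22 times as fast at 3.90 min. At 30.0 min the flask holds 84.8% target against 3.90% homo dimer. Its salt of the base holds 0.0597 M of acid, the amount the cover of 30.0% allows, and the target beyond that comes to 0.110 M, which stands as acid set free and protonated nucleophile. The neighbour flask with 0.15 M of free base has a cover of 75.0% and holds 0.0356 M of target beyond its salt of the base, and its unused nucleophile is 85.7% free.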